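The decalin is traced back to one open chain (eudesmane numbering). Ring B holds a [3+3] pattern: C5 (α to the C4 ketone) and C7 are latent nucleophiles, while C10 and C8 are the β-carbon and the carbonyl carbon of an enal. In the key step an amine-catalysed 6-exo Michael addition of C5 to C10 closes ring A at the quaternary centre and releases the C8 aldehyde. The tethered 2-(methoxycarbonyl)allylboronate allylates this aldehyde at once through C7, closing ring B and unveiling the C8 hydroxyl and the C11=C13 methylene. The precursor is an acyclic keto enal allylboronate with only the C1 and C6 silyloxy stereocentres.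

Key step: step 14

Remark on numbering: ring A = C1, C2, C3, C4, C5, C10; ring B = C5 to C10; C14 = methyl on C10; C11 (with ester C12 and methylene C13) on C7. TBS = tert-butyldimethylsilyl, Bpin = 4,4,5,5-tetramethyl-1,3,2-dioxaborolan-2-yl.

Assumption: the (S,S)-ProPhenol zinc catalyst of step 8 is taken to give the (R)-carbinol at C6; if the sense proves opposite, the (R,R)-ligand is used.

Step 1
Reactants: 1 (2R)-5-oxotetrahydrofuran-2-carboxylic acid
Product: 3 (5R)-5-acetyldihydrofuran-2(3H)-one, via acid chloride 2 (not isolated)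
Conditions: (COCl)2, cat. DMF, CH2Cl2, 0 °C to rt; then Me2CuLi, THF, −78 °C
Reagents that add atoms: Me2CuLi (lithium dimethylcuprate), [Li+].C[Cu-]C
Why: Acyl chloride formation followed by ketone synthesis with a Gilman cuprate, which stops at the methyl ketone and spares the lactone at −78 °C; the bought C1 stereocentre is not touched.

Step 2
Reactants: 3 (5R)-5-acetyldihydrofuran-2(3H)-one; 4 methyl (triphenylphosphoranylidene)acetate
Product: 5 methyl (2E)-3-[(2R)-5-oxotetrahydrofuran-2-yl]but-2-enoate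
Conditions: toluene, 90 °C
Reagents that add atoms: none
Why: Wittig olefination with a stabilised ylide should give the (E)-enoate (lactone carbon trans to the ester) under neutral conditions that do not enolise the α-oxygenated ketone.

Step 3
Reactants: 5 methyl (2E)-3-[(2R)-5-oxotetrahydrofuran-2-yl]but-2-enoate
Product: 6 (5R)-5-[(2E)-4-hydroxybut-2-en-2-yl]tetrahydrofuran-2-ol (lactol, both anomers)
Conditions: i-Bu2AlH (4.4 equiv), CH2Cl2, −78 °C; Rochelle salt work-up
Reagents that add atoms: none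
Why: Hydride reduction with i-Bu2AlH takes the conjugated ester to the allylic alcohol and stops the lactone at the lactol, whose aluminium hemiacetal is stable at −78 °C.

Step 4
Reactants: 6 (5R)-5-[(2E)-4-hydroxybut-2-en-2-yl]tetrahydrofuran-2-ol
Product: 7 (2E,4R)-6-(1,3-dithian-2-yl)-3-methylhex-2-ene-1,4-diol
Conditions: HS(CH2)3SH, BF3·OEt2 (0.3 equiv), CH2Cl2, −40 to −20 °C
Reagents that add atoms: 1,3-propanedithiol, SCCCS
Why: Lewis-acid thioacetalisation of the lactol (a masked γ-hydroxy aldehyde) opens the ring and installs the 1,3-dithiane as acyl-anion equivalent for C4, the low temperature keeping the allylic alcohols from ionising.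

Step 5
Reactants: 7 (2E,4R)-6-(1,3-dithian-2-yl)-3-methylhex-2-ene-1,4-diol
Product: 8 2-[(3R,4E)-3,6-bis(TBS-oxy)-4-methylhex-4-en-1-yl]-1,3-dithiane
Conditions: TBSCl, imidazole, DMF, rt
Reagents that add atoms: TBSCl, CC(C)(C)[Si](C)(C)Cl
Why: Silyl ether formation protects the C1 and C8 hydroxyls before the dithiane is metallated.

Step 6
Reactants: 8 2-[(3R,4E)-3,6-bis(TBS-oxy)-4-methylhex-4-en-1-yl]-1,3-dithiane; 9 oxirane
Product: 11 2-{2-[(3R,4E)-3,6-bis(TBS-oxy)-4-methylhex-4-en-1-yl]-1,3-dithian-2-yl}ethanol, via lithiodithiane 10 (not isolated)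
Conditions: n-BuLi, THF, −25 °C; then oxirane, −25 to 0 °C; aq. NH4Cl
Reagents that add atoms: none
Why: Corey–Seebach umpolung, in which the 2-lithio-1,3-dithiane opens oxirane and so attaches C5 and C6 to the masked C4 carbonyl.

Step 7
Reactants: 11 2-{2-[(3R,4E)-3,6-bis(TBS-oxy)-4-methylhex-4-en-1-yl]-1,3-dithian-2-yl}ethanol
Product: 12 {2-[(3R,4E)-3,6-bis(TBS-oxy)-4-methylhex-4-en-1-yl]-1,3-dithian-2-yl}acetaldehyde
Conditions: SO3·pyridine, DMSO, i-Pr2NEt, CH2Cl2, 0 °C
Reagents that add atoms: none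
Why: Parikh–Doering oxidation gives the C6 aldehyde and tolerates the thioacetal sulfur.

Step 8
Reactants: 12 {2-[(3R,4E)-3,6-bis(TBS-oxy)-4-methylhex-4-en-1-yl]-1,3-dithian-2-yl}acetaldehyde; 13 methyl propiolate
Product: 15 methyl (4R)-5-{2-[(3R,4E)-3,6-bis(TBS-oxy)-4-methylhex-4-en-1-yl]-1,3-dithian-2-yl}-4-hydroxypent-2-ynoate, via zinc acetylide 14 (not isolated)
Conditions: Me2Zn (3 equiv), (S,S)-ProPhenol (20 mol %), Ph3P=O (40 mol %), toluene, 4 °C; aq. NH4Cl
Reagents that add atoms: none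
Why: Catalytic asymmetric alkynylation of the aldehyde, in which the chiral dinuclear zinc catalyst delivers the zinc acetylide to one carbonyl face and so sets C6 by catalyst control.

Step 9
Reactants: 15 methyl (4R)-5-{2-[(3R,4E)-3,6-bis(TBS-oxy)-4-methylhex-4-en-1-yl]-1,3-dithian-2-yl}-4-hydroxypent-2-ynoate
Product: 16 the C6 TBS ether of 15 (methyl (4R)-4-(TBS-oxy)pent-2-ynoate carrying the same dithiane side chain)
Conditions: TBSOTf, 2,6-lutidine, CH2Cl2, −78 °C
Reagents that add atoms: TBSOTf, CC(C)(C)[Si](C)(C)OS(=O)(=O)C(F)(F)F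
Why: Silyl ether formation under non-nucleophilic conditions protects the C6 hydroxyl without isomerising the γ-oxygenated ynoate.

Step 10
Reactants: 16 the C6 TBS ether of 15; 17 2-(iodomethyl)-4,4,5,5-tetramethyl-1,3,2-dioxaborolane
Product: 19 methyl (2Z,4R)-2-(Bpin-methyl)-4-(TBS-oxy)-5-{2-[(3R,4E)-3,6-bis(TBS-oxy)-4-methylhex-4-en-1-yl]-1,3-dithian-2-yl}pent-2-enoate (C6 cis to the ester, CH2Bpin trans to C6), via vinylalane 18 (not isolated)
Conditions: i-Bu2AlH, HMPA, THF, 0 °C; then ICH2Bpin (17), 0 °C to rt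
Reagents that add atoms: none
Why: Conjugate hydroalumination of the ynoate (syn addition, H to C7 and Al to C11) followed by C-alkylation of the α-aluminio enoate with retention should fix the alkene geometry so that CH2Bpin is trans to C6.

Step 11
Reactants: 19 methyl (2Z,4R)-2-(Bpin-methyl)-4-(TBS-oxy)-5-{dithianyl}pent-2-enoate
Product: 20 methyl (2Z,4R,9R,10E)-2-(Bpin-methyl)-4,9,12-tris(TBS-oxy)-10-methyl-6-oxododeca-2,10-dienoate
Conditions: MeI, CaCO3, MeCN/H2O (9:1), 40 °C
Reagents that add atoms: water, O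
Why: Alkylative dithiane hydrolysis (S-methylation, then hydrolysis of the sulfonium) unmasks the C4 ketone under non-oxidising, near-neutral conditions that the allylboronate and the silyl ethers should survive.

Step 12
Reactants: 20 methyl (2Z,4R,9R,10E)-2-(Bpin-methyl)-4,9,12-tris(TBS-oxy)-10-methyl-6-oxododeca-2,10-dienoate
Product: 21 methyl (2Z,4R,9R,10E)-2-(Bpin-methyl)-4,9-bis(TBS-oxy)-12-hydroxy-10-methyl-6-oxododeca-2,10-dienoate
Conditions: PPTS (0.3 equiv), MeOH/CH2Cl2, 0 °C
Reagents that add atoms: none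
Why: Acid-catalysed methanolysis cleaves the unhindered primary allylic silyl ether selectively over the two secondary ones.

Step 13
Reactants: 21 methyl (2Z,4R,9R,10E)-2-(Bpin-methyl)-4,9-bis(TBS-oxy)-12-hydroxy-10-methyl-6-oxododeca-2,10-dienoate
Product: 22 methyl (2Z,4R,9R,10E)-2-(Bpin-methyl)-4,9-bis(TBS-oxy)-10-methyl-6,12-dioxododeca-2,10-dienoate
Conditions: MnO2, CH2Cl2, rt
Reagents that add atoms: none
Why: Allylic oxidation with MnO2 is chemoselective for the allylic alcohol and keeps the (E)-geometry of the new enal.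

Step 14
Reactants: 22 methyl (2Z,4R,9R,10E)-2-(Bpin-methyl)-4,9-bis(TBS-oxy)-10-methyl-6,12-dioxododeca-2,10-dienoate
Product: 25 methyl 1β,6α-bis(TBS-oxy)-8α-hydroxy-4-oxo-15-nor-5αH,7αH-eudesm-11(13)-en-12-oate, via Michael adduct 23 (not isolated), via pinacol borate 24 (not isolated)
Conditions: (S)-2-[diphenyl(trimethylsilyloxy)methyl]pyrrolidine (30 mol %), 4-nitrobenzoic acid (30 mol %), H2O (2 equiv), toluene, rt then 45 °C; aq. NH4Cl work-up
Reagents that add atoms: none
Why: Proposed new method: the secondary amine condenses with the enal to an iminium ion whose C10 is attacked by C5 of the acid-generated enol of the C4 ketone, hydrolysis of the resulting enamine frees the saturated C8 aldehyde, and this aldehyde is allylated at once by the tethered allylboronate through a closed six-membered chair transition state to give borate 24, hydrolysed on work-up; the closest known reaction types are the amine-catalysed intramolecular Michael addition of carbonyl donors to enals (including iminium additions that create quaternary β-carbons) and the carbonyl allylboration with 2-alkoxycarbonyl allylboronates, here joined in one flask. Ring A closes in a 6-(enolendo)-exo-trig mode (only the enol towards C5 can reach C10, the enol towards C3 would need a four-membered ring) and ring B by 6-exo-trig attack of C7 on the C8 carbonyl inside a chair–chair, trans-decalin-like array. C10 (R) is set by the catalyst, whose diphenyl(silyloxy)methyl group shields one face of the (E)-iminium, so that C5 adds to the open face in the arrangement with the C1–O bond anti to the forming bond, the methyl pseudo-axial and the C9 arm pseudo-equatorial; C5 is epimerisable and is funnelled to the isomer with the C6 chain equatorial (5α-H), the only one that fits the chair–chair allylboration. C7 and C8 follow from the boronate geometry (CH2B trans to C6), which in the chair transition state places the C7 side chain and the C8 oxygen both equatorial (trans), the equatorial C6 silyl ether fixing the face. The step needs chemoselectivity (the deactivated allylboronate must ignore the conjugated, remote enal until the Michael step has made the reactive, proximate aldehyde) and face selectivity at C10 (catalyst control), and the C6 silyl ether should not be eliminated because only enol and enamine, never a free enolate, are involved.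

Step 15
Reactants: 26 methyl 2-(hydroxymethyl)acrylate
Product: 27 methyl 2-[(TBS-oxy)methyl]acrylate
Conditions: TBSCl, imidazole, CH2Cl2, 0 °C to rt
Reagents that add atoms: TBSCl, CC(C)(C)[Si](C)(C)Cl
Why: Silyl ether formation masks the primary hydroxyl of the side-chain acid.

Step 16
Reactants: 27 methyl 2-[(TBS-oxy)methyl]acrylate
Product: 28 2-[(TBS-oxy)methyl]acrylic acid
Conditions: LiOH, THF/H2O, 0 °C; then dilute HCl to pH 4
Reagents that add atoms: LiOH, [Li+].[OH-]
Why: Ester saponification under mild conditions that leave the primary silyl ether in place.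

Step 17
Reactants: 25 methyl 1β,6α-bis(TBS-oxy)-8α-hydroxy-4-oxo-15-nor-5αH,7αH-eudesm-11(13)-en-12-oate; 28 2-[(TBS-oxy)methyl]acrylic acid
Product: 30 methyl 1β,6α-bis(TBS-oxy)-8α-{2-[(TBS-oxy)methyl]acryloyloxy}-4-oxo-15-nor-5αH,7αH-eudesm-11(13)-en-12-oate, via mixed anhydride 29 (not isolated)
Conditions: 2,4,6-trichlorobenzoyl chloride, Et3N, THF, rt; then 25, DMAP (cat.), toluene, rt
Reagents that add atoms: none
Why: Yamaguchi esterification acylates the only free hydroxyl (C8, equatorial), the C1 and C6 oxygens being silylated.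

Step 18
Reactants: 30 methyl 1β,6α-bis(TBS-oxy)-8α-{2-[(TBS-oxy)methyl]acryloyloxy}-4-oxo-15-nor-5αH,7αH-eudesm-11(13)-en-12-oate
Product: 31 methyl 1β,6α-dihydroxy-8α-[2-(hydroxymethyl)acryloyloxy]-4-oxo-15-nor-5αH,7αH-eudesm-11(13)-en-12-oate (target)
Conditions: HF·pyridine, pyridine, THF, 0 °C to rt
Reagents that add atoms: none
Why: Fluoride-mediated desilylation in a buffered, non-basic medium removes the three silyl ethers and should avoid acyl migration, lactonisation onto C12 and β-elimination of the C6 hydroxyl.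

Compound list

1 | (2R)-5-oxotetrahydrofuran-2-carboxylic acid | O=C(O)[C@H]1CCC(=O)O1 | starting material
2 | (2R)-5-oxotetrahydrofuran-2-carbonyl chloride | O=C(Cl)[C@H]1CCC(=O)O1 | intermediate
3 | (5R)-5-acetyldihydrofuran-2(3H)-one | CC(=O)[C@H]1CCC(=O)O1 | intermediate
4 | methyl (triphenylphosphoranylidene)acetate | COC(=O)C=P(c1ccccc1)(c1ccccc1)c1ccccc1 | starting material
5 | methyl (2E)-3-[(2R)-5-oxotetrahydrofuran-2-yl]but-2-enoate | COC(=O)/C=C(\C)[C@H]1CCC(=O)O1 | intermediate
6 | (5R)-5-[(2E)-4-hydroxybut-2-en-2-yl]tetrahydrofuran-2-ol (lactol, both anomers) | OC/C=C(\C)[C@H]1CCC(O)O1 | intermediate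
7 | (2E,4R)-6-(1,3-dithian-2-yl)-3-methylhex-2-ene-1,4-diol | OC/C=C(\C)[C@H](O)CCC1SCCCS1 | intermediate
8 | 2-[(3R,4E)-3,6-bis(TBS-oxy)-4-methylhex-4-en-1-yl]-1,3-dithiane | CC(C)(C)[Si](C)(C)OC/C=C(\C)[C@H](O[Si](C)(C)C(C)(C)C)CCC1SCCCS1 | intermediate
9 | oxirane | C1CO1 | starting material
10 | 2-lithio derivative of 8 | CC(C)(C)[Si](C)(C)OC/C=C(\C)[C@H](O[Si](C)(C)C(C)(C)C)CCC1([Li])SCCCS1 | intermediate
11 | 2-{2-[(3R,4E)-3,6-bis(TBS-oxy)-4-methylhex-4-en-1-yl]-1,3-dithian-2-yl}ethanol | CC(C)(C)[Si](C)(C)OC/C=C(\C)[C@H](O[Si](C)(C)C(C)(C)C)CCC1(CCO)SCCCS1 | intermediate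
12 | {2-[(3R,4E)-3,6-bis(TBS-oxy)-4-methylhex-4-en-1-yl]-1,3-dithian-2-yl}acetaldehyde | CC(C)(C)[Si](C)(C)OC/C=C(\C)[C@H](O[Si](C)(C)C(C)(C)C)CCC1(CC=O)SCCCS1 | intermediate
13 | methyl propiolate | C#CC(=O)OC | starting material
14 | methyl 3-(methylzincio)propiolate (zinc acetylide) | C[Zn]C#CC(=O)OC | intermediate
15 | methyl (4R)-5-{2-[(3R,4E)-3,6-bis(TBS-oxy)-4-methylhex-4-en-1-yl]-1,3-dithian-2-yl}-4-hydroxypent-2-ynoate | CC(C)(C)[Si](C)(C)OC/C=C(\C)[C@H](O[Si](C)(C)C(C)(C)C)CCC1(C[C@@H](O)C#CC(=O)OC)SCCCS1 | intermediate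
16 | C6 TBS ether of 15 | CC(C)(C)[Si](C)(C)OC/C=C(\C)[C@H](O[Si](C)(C)C(C)(C)C)CCC1(C[C@@H](O[Si](C)(C)C(C)(C)C)C#CC(=O)OC)SCCCS1 | intermediate
17 | 2-(iodomethyl)-4,4,5,5-tetramethyl-1,3,2-dioxaborolane | CC1(C)OB(CI)OC1(C)C | starting material
18 | α-(diisobutylaluminio) enoate from syn-hydroalumination of 16 (C6 cis to the ester) | CC(C)(C)[Si](C)(C)OC/C=C(\C)[C@H](O[Si](C)(C)C(C)(C)C)CCC1(C[C@@H](O[Si](C)(C)C(C)(C)C)/C=C(/[Al](CC(C)C)CC(C)C)C(=O)OC)SCCCS1 | intermediate
19 | methyl (2Z,4R)-2-(Bpin-methyl)-4-(TBS-oxy)-5-{2-[(3R,4E)-3,6-bis(TBS-oxy)-4-methylhex-4-en-1-yl]-1,3-dithian-2-yl}pent-2-enoate | CC(C)(C)[Si](C)(C)OC/C=C(\C)[C@H](O[Si](C)(C)C(C)(C)C)CCC1(C[C@@H](O[Si](C)(C)C(C)(C)C)/C=C(/CB2OC(C)(C)C(C)(C)O2)C(=O)OC)SCCCS1 | intermediate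
20 | methyl (2Z,4R,9R,10E)-2-(Bpin-methyl)-4,9,12-tris(TBS-oxy)-10-methyl-6-oxododeca-2,10-dienoate | CC(C)(C)[Si](C)(C)OC/C=C(\C)[C@H](O[Si](C)(C)C(C)(C)C)CCC(=O)C[C@@H](O[Si](C)(C)C(C)(C)C)/C=C(/CB1OC(C)(C)C(C)(C)O1)C(=O)OC | intermediate
21 | methyl (2Z,4R,9R,10E)-2-(Bpin-methyl)-4,9-bis(TBS-oxy)-12-hydroxy-10-methyl-6-oxododeca-2,10-dienoate | OC/C=C(\C)[C@H](O[Si](C)(C)C(C)(C)C)CCC(=O)C[C@@H](O[Si](C)(C)C(C)(C)C)/C=C(/CB1OC(C)(C)C(C)(C)O1)C(=O)OC | intermediate
22 | methyl (2Z,4R,9R,10E)-2-(Bpin-methyl)-4,9-bis(TBS-oxy)-10-methyl-6,12-dioxododeca-2,10-dienoate | O=C/C=C(\C)[C@H](O[Si](C)(C)C(C)(C)C)CCC(=O)C[C@@H](O[Si](C)(C)C(C)(C)C)/C=C(/CB1OC(C)(C)C(C)(C)O1)C(=O)OC | intermediate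
23 | Michael adduct: ring A cyclohexanone with C10 bearing methyl and CH2CHO, C1 TBS-oxy, C5 bearing the C6(TBS-oxy) allylboronate chain | O=CC[C@@]1(C)[C@H](O[Si](C)(C)C(C)(C)C)CCC(=O)[C@@H]1[C@@H](O[Si](C)(C)C(C)(C)C)/C=C(/CB2OC(C)(C)C(C)(C)O2)C(=O)OC | intermediate
24 | C8 O-Bpin borate of 25 | CC1(C)OB(O[C@H]2C[C@@]3(C)[C@H](O[Si](C)(C)C(C)(C)C)CCC(=O)[C@@H]3[C@@H](O[Si](C)(C)C(C)(C)C)[C@@H]2C(=C)C(=O)OC)OC1(C)C | intermediate
25 | methyl 1β,6α-bis(TBS-oxy)-8α-hydroxy-4-oxo-15-nor-5αH,7αH-eudesm-11(13)-en-12-oate | O[C@H]1C[C@@]2(C)[C@H](O[Si](C)(C)C(C)(C)C)CCC(=O)[C@@H]2[C@@H](O[Si](C)(C)C(C)(C)C)[C@@H]1C(=C)C(=O)OC | intermediate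
26 | methyl 2-(hydroxymethyl)acrylate | C=C(CO)C(=O)OC | starting material
27 | methyl 2-[(TBS-oxy)methyl]acrylate | C=C(CO[Si](C)(C)C(C)(C)C)C(=O)OC | intermediate
28 | 2-[(TBS-oxy)methyl]acrylic acid | C=C(CO[Si](C)(C)C(C)(C)C)C(=O)O | intermediate
29 | mixed anhydride of 28 with 2,4,6-trichlorobenzoic acid | C=C(CO[Si](C)(C)C(C)(C)C)C(=O)OC(=O)c1c(Cl)cc(Cl)cc1Cl | intermediate
30 | methyl 1β,6α-bis(TBS-oxy)-8α-{2-[(TBS-oxy)methyl]acryloyloxy}-4-oxo-15-nor-5αH,7αH-eudesm-11(13)-en-12-oate | C=C(CO[Si](C)(C)C(C)(C)C)C(=O)O[C@H]1C[C@@]2(C)[C@H](O[Si](C)(C)C(C)(C)C)CCC(=O)[C@@H]2[C@@H](O[Si](C)(C)C(C)(C)C)[C@@H]1C(=C)C(=O)OC | intermediate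
31 | methyl 1β,6α-dihydroxy-8α-[2-(hydroxymethyl)acryloyloxy]-4-oxo-15-nor-5αH,7αH-eudesm-11(13)-en-12-oate | C=C(CO)C(=O)O[C@H]1C[C@@]2(C)[C@H](O)CCC(=O)[C@@H]2[C@@H](O)[C@@H]1C(=C)C(=O)OC | target

Total step count: 18. Longest linear sequence: 16 steps (steps 1 to 14, 17 and 18; steps 15 and 16 make acid 28).

Steps most likely to fail

1. Step 14 (bears the label). What may go wrong is a process: iminium formation on the hindered β,β-disubstituted enal and attack by the weakly nucleophilic ketone enol may be slow. Uncatalysed closure or dienamine-mediated E/Z scrambling of the iminium would then erode the face selectivity at C10 before the allylboration locks the result. Fallback with known chemistry: the domino is given up and the donor is activated instead of the acceptor. Setting out from 22, stoichiometric pyrrolidine and acetic acid in benzene (Stork enamine Michael addition, 6-exo-trig) followed by aqueous hydrolysis should give keto aldehyde 23, now isolated and freed from its C10 epimer by chromatography. A separate Sc(OTf)3-catalysed intramolecular allylboration in CH2Cl2 at 0 °C (closed chair transition state) then gives borate 24, and aqueous work-up returns the route at 25.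

2. Step 10. What may go wrong is a process: loss of alkene geometry through the aluminium allenolate, competing 1,2-reduction of the ester, and sluggish C-alkylation by the iodomethylboronate. Fallback: the geometry is set by hydrostannation and the boron is introduced by cross-coupling. Setting out from 16, palladium-catalysed syn-hydrostannation (Bu3SnH, Pd(PPh3)4, THF) should give the α-tributylstannyl enoate F1 (C6 cis to the ester). Iododestannylation (I2, CH2Cl2, 0 °C) with retention gives the α-iodo enoate F2. Negishi coupling with IZnCH2Bpin (from 17 and zinc dust; Pd2(dba)3, tri(2-furyl)phosphine, THF) returns the route at 19.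

3. Step 11. What may go wrong is a process: protodeboronation or oxidation of the allylboronate during the long, aqueous S-alkylative hydrolysis of the dithiane. Fallback: the order is changed so that boron arrives after the ketone is unmasked. Setting out from 16, MeI/CaCO3 hydrolysis of the dithiane gives the keto ynoate F3. The ketone-tolerant sequence then follows: palladium-catalysed syn-hydrostannation gives the keto α-stannyl enoate F4, iododestannylation gives the keto α-iodo enoate F5, and Negishi coupling with IZnCH2Bpin returns the route at 20.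

Further compounds

F0 | step 14 | none | none
F1 | step 10 | methyl (4R)-2-(tributylstannyl)-4-(TBS-oxy)-5-{2-[(3R,4E)-3,6-bis(TBS-oxy)-4-methylhex-4-en-1-yl]-1,3-dithian-2-yl}pent-2-enoate (C6 cis to the ester) | CC(C)(C)[Si](C)(C)OC/C=C(\C)[C@H](O[Si](C)(C)C(C)(C)C)CCC1(C[C@@H](O[Si](C)(C)C(C)(C)C)/C=C(/[Sn](CCCC)(CCCC)CCCC)C(=O)OC)SCCCS1
F2 | step 10 | methyl (4R)-2-iodo-4-(TBS-oxy)-5-{2-[(3R,4E)-3,6-bis(TBS-oxy)-4-methylhex-4-en-1-yl]-1,3-dithian-2-yl}pent-2-enoate (C6 cis to the ester) | CC(C)(C)[Si](C)(C)OC/C=C(\C)[C@H](O[Si](C)(C)C(C)(C)C)CCC1(C[C@@H](O[Si](C)(C)C(C)(C)C)/C=C(/I)C(=O)OC)SCCCS1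
F3 | step 11 | methyl (4R,9R,10E)-4,9,12-tris(TBS-oxy)-10-methyl-6-oxododec-10-en-2-ynoate | CC(C)(C)[Si](C)(C)OC/C=C(\C)[C@H](O[Si](C)(C)C(C)(C)C)CCC(=O)C[C@@H](O[Si](C)(C)C(C)(C)C)C#CC(=O)OC
F4 | step 11 | methyl (4R,9R,10E)-2-(tributylstannyl)-4,9,12-tris(TBS-oxy)-10-methyl-6-oxododeca-2,10-dienoate (C6 cis to the ester) | CC(C)(C)[Si](C)(C)OC/C=C(\C)[C@H](O[Si](C)(C)C(C)(C)C)CCC(=O)C[C@@H](O[Si](C)(C)C(C)(C)C)/C=C(/[Sn](CCCC)(CCCC)CCCC)C(=O)OC
F5 | step 11 | methyl (4R,9R,10E)-2-iodo-4,9,12-tris(TBS-oxy)-10-methyl-6-oxododeca-2,10-dienoate (C6 cis to the ester) | CC(C)(C)[Si](C)(C)OC/C=C(\C)[C@H](O[Si](C)(C)C(C)(C)C)CCC(=O)C[C@@H](O[Si](C)(C)C(C)(C)C)/C=C(/I)C(=O)OC
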